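**Assumption (one line):** atoms are labelled C1–C15 along the target SMILES (C1 = acetoxy carbon, C2H=C3(Me), C4 = ring C=O, C5=C6H, C7 = O-bearing methyl carbon, C8, C9, C10 = OCH, C11 = CMe2, C12, C13, C14 = CHMe, C15 = macrocyclic C=O); in these labels the target is 1S,7S,10S,14R, and 4-methylpent-4-en-1-ol is taken as commercial.

## Retrosynthetic overview

1. Target ⇐ 22 (C1–H) by late acetoxylation at C1.
2. 22 ⇐ p-quinol 20 by ring contraction: the in-ring carbon C2 shifts from C15 to C1, C15 becomes the ketone and the C6 hydroxyl is lost, giving the cyclopentenone and the C5=C6 enone; 20 ⇐ phenol 18 by dearomatisation.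
3. 18 (twelve-membered metacyclophane) ⇐ phenol aldehyde 16 by ortho-hydroxyalkylation (C5–C6).
4. 16 ⇐ oxolane 5 + vinyl triflate 11 by B-alkyl Suzuki coupling (C13–C14), then asymmetric hydrogenation (C14); 11 ⇐ 2-methylphenol + acetyl chloride.
5. 5 ⇐ dienol 4 (oxidative cyclisation, trans-oxolane, C7) ⇐ 4-methylpent-4-en-1-ol + 1,1-dimethylallene (C10–C11, C10). Ring order: oxolane, then twelve-membered ring, then five-membered ring.

## Route

**Step 1**
Reactants: 1 4-methylpent-4-en-1-ol; 2 3-methylbuta-1,2-diene
Product: 4 (4S)-3,3,7-trimethylocta-1,7-dien-4-ol, via 4-methylpent-4-enal 3 (not isolated)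
Conditions: [Ir(cod)Cl]2 (2.5 mol%), SEGPHOS (5 mol%, enantiomer giving 4S), 4-cyano-3-nitrobenzoic acid (10 mol%), Cs2CO3 (20 mol%), 2 (3 equiv), toluene, 70 °C
Reagents that add atoms: none
Why: Krische carbonyl tert-prenylation by transfer hydrogenation: the catalyst dehydrogenates 1 to aldehyde 3, hydrometalates the allene and adds the 1,1-dimethylallyl unit through its substituted terminus in a closed chair transition state, the chiral ligand setting C10 as S.

**Step 2**
Reactants: 4 (4S)-3,3,7-trimethylocta-1,7-dien-4-ol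
Product: 5 [(2S,5S)-2-methyl-5-(2-methylbut-3-en-2-yl)oxolan-2-yl]methanol
Conditions: Co(modp)2 [bis(1-morpholinocarbamoyl-4,4-dimethyl-1,3-pentanedionato)cobalt] (10 mol%), t-BuOOH (10 mol%), O2 (1 atm), i-PrOH, 55 °C
Reagents that add atoms: dioxygen, O=O
Why: Mukaiyama-type aerobic oxidative cyclisation of a pent-4-en-1-ol: 5-exo closure onto the 1,1-disubstituted alkene through a chair-like transition state with the bulky C10 substituent pseudo-equatorial gives the 2,5-trans oxolane (C7 set as S relative to C10), the C6 radical is trapped by O2 and reduced to CH2OH, and the homoallylic vinyl group cannot cyclise.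

**Step 3**
Reactants: 6 2-methylphenol; 7 acetyl chloride
Product: 9 1-(4-hydroxy-3-methylphenyl)ethan-1-one, via 2-methylphenyl acetate 8 (not isolated)
Conditions: 7 (1.1 equiv), CF3SO3H (neat), 0 → 25 °C
Reagents that add atoms: none
Why: O-acylation followed by acid-promoted Fries rearrangement (Friedel–Crafts acylation) places the acetyl group para to the hydroxyl, the carbon that becomes C15; no stereocentre is formed.

**Step 4**
Reactants: 9 1-(4-hydroxy-3-methylphenyl)ethan-1-one
Product: 11 2-methyl-4-[1-(trifluoromethanesulfonyloxy)ethenyl]phenyl trifluoromethanesulfonate, via 4-acetyl-2-methylphenyl triflate 10 (not isolated)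
Conditions: Tf2O (2.5 equiv), 2,6-di-tert-butyl-4-methylpyridine (3 equiv), CH2Cl2, 0 → 25 °C
Reagents that add atoms: trifluoromethanesulfonic anhydride, O=S(=O)(OS(=O)(=O)C(F)(F)F)C(F)(F)F
Why: the phenol is sulfonylated first and the aryl methyl ketone is then converted into the 1-arylvinyl triflate (Stang vinyl triflate synthesis), the aryl triflate doubling as phenol protection.

**Step 5**
Reactants: 5 [(2S,5S)-2-methyl-5-(2-methylbut-3-en-2-yl)oxolan-2-yl]methanol; 11 2-methyl-4-[1-(trifluoromethanesulfonyloxy)ethenyl]phenyl trifluoromethanesulfonate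
Product: 13 4-{5-[(2S,5S)-5-(hydroxymethyl)-5-methyloxolan-2-yl]-5-methylhex-1-en-2-yl}-2-methylphenyl trifluoromethanesulfonate, via B-alkyl-9-BBN borinate 12 (not isolated)
Conditions: 5, 9-BBN-H (2.3 equiv), THF, 0 → 25 °C; then 11 (1.1 equiv), PdCl2(dppf) (5 mol%), AsPh3 (5 mol%), K3PO4 (3 M aq., 3 equiv), DMF, 25 °C
Reagents that add atoms: none
Why: anti-Markovnikov hydroboration of the neopentyl-type vinyl group (the alcohol is masked in situ as a borinate) and B-alkyl Suzuki–Miyaura coupling form C13–C14, the alkenyl triflate undergoing oxidative addition far faster than the hindered aryl triflate at room temperature.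

**Step 6**
Reactants: 13 (alkene from step 5)
Product: 14 4-{(2R)-5-[(2S,5S)-5-(hydroxymethyl)-5-methyloxolan-2-yl]-5-methylhexan-2-yl}-2-methylphenyl trifluoromethanesulfonate
Conditions: [Ir(cod)(ThrePHOX)]BArF (1 mol%, ligand enantiomer giving 14R), H2 (1 bar), CH2Cl2, 25 °C
Reagents that add atoms: none
Why: Pfaltz-type asymmetric hydrogenation of an unfunctionalised 1,1-disubstituted aryl alkene at low hydrogen pressure sets the benzylic centre C14 as R under catalyst control, leaving the aryl triflate and the oxolane untouched.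

**Step 7**
Reactants: 14 (alcohol from step 6)
Product: 15 4-{(2R)-5-[(2S,5S)-5-formyl-5-methyloxolan-2-yl]-5-methylhexan-2-yl}-2-methylphenyl trifluoromethanesulfonate
Conditions: Dess–Martin periodinane (1.3 equiv), CH2Cl2, 0 → 25 °C
Reagents that add atoms: none
Why: Dess–Martin oxidation gives the non-enolisable α-alkoxy aldehyde (C6) and is run before the phenol is unmasked because hypervalent iodine reagents attack free electron-rich phenols.

**Step 8**
Reactants: 15 (aldehyde triflate from step 7)
Product: 16 (2S,5S)-5-[(5R)-5-(4-hydroxy-3-methylphenyl)-2-methylhexan-2-yl]-2-methyloxolane-2-carbaldehyde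
Conditions: Et4NOH (35% aq., 1.5 equiv), 1,4-dioxane, 25 °C; pH 7 buffer
Reagents that add atoms: none
Why: hydroxide attacks sulfur of the aryl triflate (S–O cleavage) and frees the phenol under conditions the quaternary, non-enolisable aldehyde tolerates.

**Step 9**
Reactants: 16 (phenol aldehyde from step 8)
Product: 18 macrocyclic phenol (twelve-membered metacyclophane; C5–C6 bond formed; C6 carbinol as both epimers), via bromomagnesium phenoxide 17 (not isolated)
Conditions: MgBr2·OEt2 (2 equiv), Et3N (3 equiv), CH2Cl2, slow addition to 1 mM, 25 → 40 °C; aq. NH4Cl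
Reagents that add atoms: none
Why: Casiraghi-type ortho-specific hydroxyalkylation of an ArOMgBr phenoxide, in which Mg holds phenoxide and aldehyde (the oxolane oxygen assisting chelation), attacks through the only free ortho carbon C5 and closes the twelve-membered ring at high dilution; the new C6 carbinol centre is not controlled and is erased in step 11.

**Step 10**
Reactants: 18 (macrocyclic phenol from step 9)
Product: 20 macrocyclic p-quinol (4-hydroxycyclohexa-2,5-dienone; OH on C15; C15 and C6 as epimer mixtures), via para-hydroperoxy dienone 19 (not isolated)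
Conditions: KHSO5 (as 2KHSO5·KHSO4·K2SO4, 4 equiv), NaHCO3, MeCN/H2O (2:1), 0 → 25 °C; then Me2S
Reagents that add atoms: potassium peroxymonosulfate, [K+].[O-]S(=O)(=O)OO
Why: singlet-oxygen dearomatisation of a para-alkylphenol gives the para-hydroperoxy dienone, which Me2S reduces to the p-quinol; the configuration at C15 is irrelevant because C15 becomes a ketone in step 11.

**Step 11**
Reactants: 20 (p-quinol from step 10)
Product: 22 1-deacetoxy target (C1–H; ring-contracted cyclopentenone with E exocyclic C5=C6 enone), via ring-contracted aldol 21 (not isolated)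
Conditions: KOt-Bu (2.2 equiv), 18-crown-6 (0.2 equiv), THF/t-BuOH (4:1), 0 → 40 °C; AcOH quench
Reagents that add atoms: none
Why: Proposed new method: alkoxide-triggered vinylogous α-ketol (acyloin-type) ring contraction of a p-quinol coupled to E1cB dehydration — the C15–OK alkoxide pushes the in-ring sp2 carbon C2 from C15 onto the enone β-carbon C1 (a 1,2-shift of the carbon skeleton through a bicyclo[3.1.0]-like transition state), C15 becomes the ketone, the C4–C5 enolate expels the C6 hydroxide to give the ring-enforced E exocyclic enone, and the product is parked as its C1 dienolate, which also shields C14 from epimerisation; the C2-to-C1 mode should beat the C1-to-C2 mode because the C6–O bond lowers the acceptor orbital at C1 and only that mode ends in elimination, while alkyl (C14) migration is disfavoured under anionic conditions; the closest known reaction types are the base-mediated acyloin ring contraction of 6-hydroxycyclohexadienones (humulone to isohumulone), the benzilic acid ring contraction of hydroxyquinones and the light-induced type A rearrangement of 4-substituted cyclohexadienones; C1 forms as an enolisable CH centre and is fixed in step 12.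

**Step 12**
Reactants: 22 (1-deacetoxy target from step 11)
Product: 23 target CNP0144863.1 (1S,7S,10S,14R)
Conditions: Pb(OAc)4 (1.2 equiv), benzene/AcOH (10:1), 25 °C
Reagents that add atoms: lead tetraacetate, CC(=O)O[Pb](OC(C)=O)(OC(C)=O)OC(C)=O
Why: Pb(OAc)4 α-acetoxylation of an enolised, doubly activated ketone: C1–H (α to C15=O and vinylogous to C4=O) is the most acidic site, Pb binds the enol oxygen and transfers acetate to C1 from the face of the planar dienol not covered by the C11–C14 arc of the twelve-membered ring (biased by the trans-bridged oxolane and the C14 methyl), which is expected to give 1S; this facial preference is not proven and is covered by a fallback.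

## Compound list

1 | 4-methylpent-4-en-1-ol | OCCCC(C)=C | starting material
2 | 3-methylbuta-1,2-diene (1,1-dimethylallene) | CC(C)=C=C | starting material
3 | 4-methylpent-4-enal | O=CCCC(C)=C | intermediate
4 | (4S)-3,3,7-trimethylocta-1,7-dien-4-ol | C=C(C)CC[C@H](O)C(C)(C)C=C | intermediate
5 | [(2S,5S)-2-methyl-5-(2-methylbut-3-en-2-yl)oxolan-2-yl]methanol (CH2OH and side chain trans) | OC[C@]1(C)CC[C@H](O1)C(C)(C)C=C | intermediate
6 | 2-methylphenol | Cc1ccccc1O | starting material
7 | acetyl chloride | CC(Cl)=O | starting material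
8 | 2-methylphenyl acetate | CC(=O)Oc1ccccc1C | intermediate
9 | 1-(4-hydroxy-3-methylphenyl)ethan-1-one | CC(=O)c1ccc(O)c(C)c1 | intermediate
10 | 4-acetyl-2-methylphenyl trifluoromethanesulfonate | CC(=O)c1ccc(OS(=O)(=O)C(F)(F)F)c(C)c1 | intermediate
11 | 2-methyl-4-[1-(trifluoromethanesulfonyloxy)ethenyl]phenyl trifluoromethanesulfonate | C=C(OS(=O)(=O)C(F)(F)F)c1ccc(OS(=O)(=O)C(F)(F)F)c(C)c1 | intermediate
12 | B-alkyl-9-BBN borinate (5 hydroborated at the vinyl terminus C13; CH2OH as its O–9-BBN borinate) | C1CCC2CCCC1B2OC[C@]1(C)CC[C@H](O1)C(C)(C)CCB1C2CCCC1CCC2 | intermediate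
13 | 4-{5-[(2S,5S)-5-(hydroxymethyl)-5-methyloxolan-2-yl]-5-methylhex-1-en-2-yl}-2-methylphenyl trifluoromethanesulfonate | OC[C@]1(C)CC[C@H](O1)C(C)(C)CCC(=C)c1ccc(OS(=O)(=O)C(F)(F)F)c(C)c1 | intermediate
14 | 4-{(2R)-5-[(2S,5S)-5-(hydroxymethyl)-5-methyloxolan-2-yl]-5-methylhexan-2-yl}-2-methylphenyl trifluoromethanesulfonate | OC[C@]1(C)CC[C@H](O1)C(C)(C)CC[C@@H](C)c1ccc(OS(=O)(=O)C(F)(F)F)c(C)c1 | intermediate
15 | 4-{(2R)-5-[(2S,5S)-5-formyl-5-methyloxolan-2-yl]-5-methylhexan-2-yl}-2-methylphenyl trifluoromethanesulfonate | O=C[C@]1(C)CC[C@H](O1)C(C)(C)CC[C@@H](C)c1ccc(OS(=O)(=O)C(F)(F)F)c(C)c1 | intermediate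
16 | (2S,5S)-5-[(5R)-5-(4-hydroxy-3-methylphenyl)-2-methylhexan-2-yl]-2-methyloxolane-2-carbaldehyde | O=C[C@]1(C)CC[C@H](O1)C(C)(C)CC[C@@H](C)c1ccc(O)c(C)c1 | intermediate
17 | bromomagnesium phenoxide of 16 (ArOMgBr) | O=C[C@]1(C)CC[C@H](O1)C(C)(C)CC[C@@H](C)c1ccc(O[Mg]Br)c(C)c1 | intermediate
18 | macrocyclic phenol, twelve-membered metacyclophane: aromatic C5 (ortho to OH) bonded to C6H(OH); 7S,10S,14R; C6 as both epimers | OC1[C@]2(C)CC[C@H](O2)C(C)(C)CC[C@@H](C)c2cc(C)c(O)c1c2 | intermediate
19 | para-hydroperoxy dienone (18 dearomatised, OOH on C15; C6 and C15 epimer mixtures) | OC1[C@]2(C)CC[C@H](O2)C(C)(C)CC[C@@H](C)C2(OO)C=C(C)C(=O)C1=C2 | intermediate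
20 | macrocyclic p-quinol: ring C15(OH)–C2H=C3(Me)–C4(=O)–C5(=C1H), C5 bearing C6H(OH); 7S,10S,14R; C6 and C15 epimer mixtures | OC1[C@]2(C)CC[C@H](O2)C(C)(C)CC[C@@H](C)C2(O)C=C(C)C(=O)C1=C2 | intermediate
21 | ring-contracted aldol: C15 ketone on C1, C5–H, C6–OH; C1, C5 and C6 epimer mixtures | OC1[C@]2(C)CC[C@H](O2)C(C)(C)CC[C@@H](C)C(=O)C2C=C(C)C(=O)C12 | intermediate
22 | 1-deacetoxy target: cyclopentenone C1H(C15=O)–C2H=C3(Me)–C4(=O)–C5(=C6H), E enone; 7S,10S,14R; C1 epimers interconvert through the enol | C12C=C(C)C(=O)/C1=C/[C@]1(C)CC[C@H](O1)C(C)(C)CC[C@@H](C)C2=O | intermediate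
23 | CNP0144863.1 (1S,7S,10S,14R) | CC(=O)O[C@@]12C=C(C)C(=O)/C1=C/[C@]1(C)CC[C@H](O1)C(C)(C)CC[C@@H](C)C2=O | target

## Step count and risks

Total step count: 12. Longest linear sequence: 10 (steps 3–12 from 2-methylphenol; equally steps 1, 2 and 5–12 from 1).

Three steps most likely to fail:

Step 11 (the proposed new ring contraction). The shift may not occur thermally, or the C1-to-C2 mode may compete. The fallback uses known photochemistry and sets out from 20: irradiation (350 nm, MeCN, 0 °C) triggers the type A cyclohexadienone photorearrangement to the bicyclo[3.1.0]hexenone cyclopropanol F1 (C15 bonded to C1 and C5). K2CO3 in MeOH (40 °C) then opens this β-keto cyclopropanol by retro-aldol cleavage of C15–C5 to aldol 21 and dehydrates it, coming back to the route at 22.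

Step 9 (macrocyclisation by ortho-hydroxyalkylation). Ring closure to a twelve-membered metacyclophane at a hindered aldehyde may be slow or give oligomers. The fallback sets out from 16: N-iodosuccinimide (MeCN, 0 °C) iodinates the only free ortho position to give the iodophenol aldehyde F2, and Nozaki–Hiyama–Kishi addition (CrCl2, NiCl2 cat., DMSO/THF, 2 mM) closes the ring, coming back at 18.

Step 12 (facial selectivity at C1). Substrate control by the macrocycle may be low or opposite. The fallback sets out from 22 and uses reagent control: the K dienolate (KN(SiMe3)2, THF, −78 °C) is hydroxylated with the matching enantiomer of (camphorsulfonyl)oxaziridine (Davis oxidation) to the tertiary C1 alcohol F3, which is acetylated (Ac2O, Sc(OTf)3 cat., MeCN, 0 °C), coming back at 23.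

## Further compounds

F1 | step 11 | bicyclo[3.1.0]hexenone cyclopropanol (C15(OH) bridging C1 and C5; five-membered ring C1–C2H=C3(Me)–C4(=O)–C5; new centres not assigned) | OC1[C@]2(C)CC[C@H](O2)C(C)(C)CC[C@@H](C)C2(O)C3C=C(C)C(=O)C123
F2 | step 9 | (2S,5S)-5-[(5R)-5-(4-hydroxy-3-iodo-5-methylphenyl)-2-methylhexan-2-yl]-2-methyloxolane-2-carbaldehyde | O=C[C@]1(C)CC[C@H](O1)C(C)(C)CC[C@@H](C)c1cc(C)c(O)c(I)c1
F3 | step 12 | 1-deacetyl target (tertiary C1 alcohol, 1S,7S,10S,14R) | O[C@@]12C=C(C)C(=O)/C1=C/[C@]1(C)CC[C@H](O1)C(C)(C)CC[C@@H](C)C2=O
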